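Everything rests on disconnecting the bond between the acetal carbon and the bridging oxygen. The 1,3-dioxine and pyran rings then merge into an eight-membered benzyl aryl ether ring (ring-A CH2, two ring-A carbons, side-chain carbon, carbinol carbon, isoquinoline C7 and C6, ether oxygen) in which the carbinol oxygen faces the CH2 group 1,5 across the ring. In one operation a quinone removes hydride from this CH2, which lies ortho and para to the ring-A oxygens, and the hydroxyl closes transannularly, creating both rings and the acetal stereocentre. The precursor is this medium ring with the free (R)-carbinol, the acetyl group masked as its acetylated carbinol and the formyl group as a dioxolane.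

Key step: step 15

Labels: ring A is the benzene ring that carries OMe, CHO and OH in the target; Cα is the ring carbon that bears the acetyl group or its precursor; the carbinol carbon is the O–CH carbon on isoquinoline C7; MOM is methoxymethyl.

Remark on the precursor: the acetyl group is kept as its acetylated carbinol until after the key step, because a β-hydroxy ketone in the medium ring could cleave by retro-aldol reaction or lose water and its α-centre is epimerisable; the formyl group is kept as a dioxolane, which avoids a palladium-catalysed formylation of a hindered aryl halide on the finished bicycle.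

Remark on regiochemistry: electrophilic halogenation of orsellinates goes to C5, so the C3 substituent needed in both building blocks is brought in by phenoxide-directed ortho-formylation.

Assumption: one enantiomer of RuCl(p-cymene)[threo-TsNCHPhCHPhNH2] is taken to give the (S)-carbinol in step 12; a calibration run settles the choice.

Step 1
Reactants: 1 methyl orsellinate
Product: 2 methyl 2-hydroxy-4-(methoxymethoxy)-6-methylbenzoate
Conditions: MOMCl, i-Pr2NEt, CH2Cl2, 0 °C to rt
Reagents that add atoms: chloromethyl methyl ether, COCCl
Why: Williamson-type O-alkylation in which the 2-hydroxyl is held in a hydrogen bond to the ester carbonyl, so that only the more acidic, unhindered 4-hydroxyl should be methoxymethylated.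

Step 2
Reactants: 2 methyl 2-hydroxy-4-(methoxymethoxy)-6-methylbenzoate
Product: 3 methyl 3-formyl-2-hydroxy-4-(methoxymethoxy)-6-methylbenzoate
Conditions: MgCl2, Et3N, (CH2O)n, MeCN, reflux
Reagents that add atoms: paraformaldehyde (as formaldehyde), C=O
Why: Casnati–Skattebøl ortho-formylation, in which the magnesium phenoxide delivers formaldehyde only ortho to its oxygen, and C3 is the single free ortho carbon.

Step 3
Reactants: 3 methyl 3-formyl-2-hydroxy-4-(methoxymethoxy)-6-methylbenzoate
Product: 4 methyl 3-formyl-2-methoxy-4-(methoxymethoxy)-6-methylbenzoate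
Conditions: MeI, K2CO3, DMF, 40 °C
Reagents that add atoms: iodomethane, CI
Why: Williamson O-methylation of the remaining chelated phenol, which needs the polar solvent and mild heating but meets no competing nucleophile.

Step 4
Reactants: 4 methyl 3-formyl-2-methoxy-4-(methoxymethoxy)-6-methylbenzoate
Product: 5 methyl 3-(1,3-dioxolan-2-yl)-2-methoxy-4-(methoxymethoxy)-6-methylbenzoate
Conditions: 1,2-bis(trimethylsilyloxy)ethane, Me3SiOTf (cat.), CH2Cl2, −78 to −20 °C; pyridine
Reagents that add atoms: 1,2-bis(trimethylsilyloxy)ethane, C[Si](C)(C)OCCO[Si](C)(C)C
Why: Noyori acetalisation with the bis-silyl ether under aprotic conditions at low temperature should mask the aldehyde as a dioxolane without touching the acid-labile MOM ether.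

Step 5
Reactants: 5 methyl 3-(1,3-dioxolan-2-yl)-2-methoxy-4-(methoxymethoxy)-6-methylbenzoate; 6 N-methoxy-N-methylacetamide
Product: 7 methyl 3-(1,3-dioxolan-2-yl)-2-methoxy-4-(methoxymethoxy)-6-(2-oxopropyl)benzoate
Conditions: LiN(i-Pr)2 (1.3 equiv), THF, −78 °C; then 6; AcOH
Reagents that add atoms: none
Why: Lateral (benzylic) lithiation of the ortho-toluate followed by acylation with the Weinreb amide, whose chelated tetrahedral adduct survives until the quench so that the ketone forms only once.

Step 6
Reactants: 7 methyl 3-(1,3-dioxolan-2-yl)-2-methoxy-4-(methoxymethoxy)-6-(2-oxopropyl)benzoate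
Product: 9 1-[4-(1,3-dioxolan-2-yl)-2-(hydroxymethyl)-3-methoxy-5-(methoxymethoxy)phenyl]propan-2-one, via lithium enolate 8 (not isolated)
Conditions: LiN(SiMe3)2 (1.1 equiv), THF, −78 °C; then LiAlH4, −78 to 0 °C; aq. potassium sodium tartrate
Reagents that add atoms: none
Why: LiAlH4 reduction of the ester with the ketone protected in the flask as its enolate (enolate protection), which hydride does not reduce and which returns the ketone on aqueous work-up.

Step 7
Reactants: 9 1-[4-(1,3-dioxolan-2-yl)-2-(hydroxymethyl)-3-methoxy-5-(methoxymethoxy)phenyl]propan-2-one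
Product: 11 7-(1,3-dioxolan-2-yl)-8-methoxy-6-(methoxymethoxy)-3-methylisoquinoline, via keto aldehyde 10 (not isolated)
Conditions: Dess–Martin periodinane, pyridine, CH2Cl2, 0 °C to rt; then NH4OAc, EtOH, rt
Reagents that add atoms: ammonium acetate, CC(=O)[O-].[NH4+]
Why: Dess–Martin oxidation of the benzylic alcohol followed by condensation of the 1,5-keto aldehyde with ammonia, which cyclises and aromatises by loss of two molecules of water (isoquinoline synthesis from a 2-(2-oxoalkyl)benzaldehyde).

Step 8
Reactants: 11 7-(1,3-dioxolan-2-yl)-8-methoxy-6-(methoxymethoxy)-3-methylisoquinoline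
Product: 12 6-hydroxy-8-methoxy-3-methylisoquinoline-7-carbaldehyde
Conditions: 3 M HCl (aq), THF, 50 °C
Reagents that add atoms: water, O
Why: Acid-catalysed hydrolysis of the dioxolane and the MOM ether should give the hydrogen-bonded, salicylaldehyde-type hydroxy aldehyde.

Step 9
Reactants: 9 1-[4-(1,3-dioxolan-2-yl)-2-(hydroxymethyl)-3-methoxy-5-(methoxymethoxy)phenyl]propan-2-one; 12 6-hydroxy-8-methoxy-3-methylisoquinoline-7-carbaldehyde
Product: 13 6-{[3-(1,3-dioxolan-2-yl)-2-methoxy-4-(methoxymethoxy)-6-(2-oxopropyl)phenyl]methoxy}-8-methoxy-3-methylisoquinoline-7-carbaldehyde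
Conditions: PPh3, DIAD, THF, 0 °C to rt
Reagents that add atoms: none
Why: Mitsunobu etherification in which the acidic ortho-formyl phenol displaces the activated primary benzylic hydroxyl of 9, O-alkylation being the normal course for a 6-hydroxyisoquinoline.

Step 10
Reactants: 13 keto aldehyde ether (ring-A benzyl ether of 12)
Product: 14 eight-membered β-hydroxy ketone, in which C7–CH(OH)–CH(COCH3)–ring A closes the ring of the benzyl aryl ether (racemic mixture of diastereomers)
Conditions: LiN(SiMe3)2 (1.05 equiv), THF (0.005 M), −78 °C; AcOH at −78 °C
Reagents that add atoms: none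
Why: Intramolecular aldol addition in which the base removes the more acidic benzylic α-proton, the aldehyde cannot enolise, high dilution and a cold quench should favour ring closure over bimolecular reaction and reversal, and neither new centre needs control because step 11 removes one and step 12 resets the other.

Step 11
Reactants: 14 eight-membered β-hydroxy ketone
Product: 15 eight-membered 1,3-diketone (C7–C(=O)–CH(COCH3)–ring A)
Conditions: IBX, EtOAc, 75 °C
Reagents that add atoms: none
Why: IBX oxidation of a β-hydroxy ketone to the 1,3-diketone, a neutral oxidation that should spare the acetals and makes Cα freely epimerisable through the enol.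

Step 12
Reactants: 15 eight-membered 1,3-diketone
Product: 16 eight-membered hydroxy ketone: ring ketone at C7 kept; Cα (R) bearing an (S)-1-hydroxyethyl group
Conditions: RuCl(p-cymene)[threo-TsNCHPhCHPhNH2] (2 mol %) as the single enantiomer that gives the (S)-carbinol, HCO2H/Et3N (5:2), CH2Cl2, 30 °C
Reagents that add atoms: none
Why: Noyori–Ikariya asymmetric transfer hydrogenation with dynamic kinetic resolution, in which only the unhindered acetyl carbonyl is reduced (the ring ketone is shielded by two ortho substituents), the catalyst sets the (S)-carbinol, and the syn hydroxy ketone usual for 2-substituted 1,3-diketones should form from the equilibrating α-carbon, which fixes Cα as (R).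

Step 13
Reactants: 16 eight-membered hydroxy ketone
Product: 17 eight-membered anti-diol: carbinol carbon (R); Cα (R); (S)-1-hydroxyethyl group
Conditions: Me4NBH(OAc)3, MeCN/AcOH (1:1), −30 °C
Reagents that add atoms: none
Why: Evans–Saksena hydroxyl-directed reduction, in which the acetoxyborohydride bound to the side-chain hydroxyl delivers hydride to the ketone face cis to the side chain, which should give the 1,3-anti diol with the new (R)-carbinol trans to the side chain on the ring.

Step 14
Reactants: 17 eight-membered anti-diol
Product: 18 key-step precursor: side-chain acetate of 17 with free ring carbinol (R); Cα now (S) by changed priorities; (S)-1-acetoxyethyl group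
Conditions: Ac2O (1.2 equiv), pyridine, 4-(dimethylamino)pyridine (cat.), CH2Cl2, 0 °C
Reagents that add atoms: acetic anhydride, CC(=O)OC(C)=O
Why: Acylation (esterification) under steric differentiation, in which the side-chain hydroxyl reacts while the ring carbinol, flanked by the doubly ortho-substituted isoquinoline carbon, should stay free.

Step 15
Reactants: 18 key-step precursor
Product: 20 bridged acetal with (S)-1-acetoxyethyl side chain (acetal carbon R; O–CH carbon R; Cα R), via oxocarbenium ion 19 (not isolated)
Conditions: DDQ (1.3 equiv), 4 Å molecular sieves, CH2Cl2, 0 °C to rt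
Reagents that add atoms: none
Why: DDQ, after charge transfer with the electron-rich ring A, abstracts hydride from the benzylic ether CH2, the only benzylic C–H that is ortho and para to the two ring-A oxygens, and the resulting aryl-stabilised oxocarbenium ion 19 is captured by the carbinol hydroxyl held 1,5 across the medium ring. The closest known reaction is the quinone oxidation of p-methoxybenzyl ethers bearing a neighbouring hydroxyl to cyclic p-methoxybenzylidene acetals (oxidative acetalisation), applied here across a ring to a benzyl aryl ether. The one new C–O bond closes the pyran ring in a 6-exo-trig mode (the C=O+ bond lies outside that ring) and at the same time the 1,3-dioxine ring in a 6-endo-trig mode (the C=O+ bond lies inside it), so the eight-membered ring is divided into the two six-membered rings. The new acetal stereocentre (R) is dictated by the (R)-carbinol, since the one-atom oxygen bridge can reach the cationic carbon from one face of the ring only. The step needs site selectivity in the hydride abstraction and chemoselectivity in the capture: the carbinol C–H sits on the electron-poor, doubly ortho-substituted isoquinoline, the Cα–H is meta to both ring-A oxygens, the dioxolane C–H is held in the arene plane by its two ortho neighbours, and the second hydroxyl is blocked as the acetate. Molecular sieves keep water away so that the cation should not be hydrolysed to the aldehyde.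

Step 16
Reactants: 20 bridged acetal with (S)-1-acetoxyethyl side chain
Product: 21 bridged acetal with free (S)-1-hydroxyethyl side chain (acetal carbon R; O–CH carbon R; Cα R)
Conditions: K2CO3 (cat.), MeOH, rt
Reagents that add atoms: none
Why: Base-catalysed transesterification (methanolysis of the acetate), safe here because the molecule holds no enolisable ketone and both acetals are stable to base.

Step 17
Reactants: 21 bridged acetal with free (S)-1-hydroxyethyl side chain
Product: 22 bridged acetal methyl ketone (acetal carbon R; O–CH carbon R; acetyl-bearing carbon S; formyl as dioxolane; phenol as MOM ether)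
Conditions: Dess–Martin periodinane, pyridine, CH2Cl2, 0 °C to rt
Reagents that add atoms: none
Why: Dess–Martin oxidation of the secondary alcohol to the methyl ketone under buffered, essentially neutral conditions, so that the now enolisable Cα, with its acetyl group on the concave face, should not epimerise.

Step 18
Reactants: 22 bridged acetal methyl ketone
Product: 23 target CNP0584953.1
Conditions: 1 M HCl (aq), THF, rt
Reagents that add atoms: water, O
Why: Acid-catalysed hydrolysis of the dioxolane and the MOM ether (global deprotection), in which the bridged acetal should survive because any opening is reversed at once by the tethered oxygen and mild acid at room temperature should not enolise the ketone.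

Compound list
1 | methyl orsellinate (methyl 2,4-dihydroxy-6-methylbenzoate) | COC(=O)c1c(C)cc(O)cc1O | starting material
2 | methyl 2-hydroxy-4-(methoxymethoxy)-6-methylbenzoate | COCOc1cc(C)c(C(=O)OC)c(O)c1 | intermediate
3 | methyl 3-formyl-2-hydroxy-4-(methoxymethoxy)-6-methylbenzoate | COCOc1cc(C)c(C(=O)OC)c(O)c1C=O | intermediate
4 | methyl 3-formyl-2-methoxy-4-(methoxymethoxy)-6-methylbenzoate | COCOc1cc(C)c(C(=O)OC)c(OC)c1C=O | intermediate
5 | methyl 3-(1,3-dioxolan-2-yl)-2-methoxy-4-(methoxymethoxy)-6-methylbenzoate | COCOc1cc(C)c(C(=O)OC)c(OC)c1C1OCCO1 | intermediate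
6 | N-methoxy-N-methylacetamide | CON(C)C(C)=O | starting material
7 | methyl 3-(1,3-dioxolan-2-yl)-2-methoxy-4-(methoxymethoxy)-6-(2-oxopropyl)benzoate | COCOc1cc(CC(C)=O)c(C(=O)OC)c(OC)c1C1OCCO1 | intermediate
8 | lithium enolate of 7 (benzylic enolate of the 2-oxopropyl group) | COCOc1cc(C=C(C)[O-])c(C(=O)OC)c(OC)c1C1OCCO1.[Li+] | intermediate (not isolated)
9 | 1-[4-(1,3-dioxolan-2-yl)-2-(hydroxymethyl)-3-methoxy-5-(methoxymethoxy)phenyl]propan-2-one | COCOc1cc(CC(C)=O)c(CO)c(OC)c1C1OCCO1 | intermediate
10 | 3-(1,3-dioxolan-2-yl)-2-methoxy-4-(methoxymethoxy)-6-(2-oxopropyl)benzaldehyde | COCOc1cc(CC(C)=O)c(C=O)c(OC)c1C1OCCO1 | intermediate (not isolated)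
11 | 7-(1,3-dioxolan-2-yl)-8-methoxy-6-(methoxymethoxy)-3-methylisoquinoline | COCOc1cc2cc(C)ncc2c(OC)c1C1OCCO1 | intermediate
12 | 6-hydroxy-8-methoxy-3-methylisoquinoline-7-carbaldehyde | COc1c(C=O)c(O)cc2cc(C)ncc12 | intermediate
13 | 6-{[3-(1,3-dioxolan-2-yl)-2-methoxy-4-(methoxymethoxy)-6-(2-oxopropyl)phenyl]methoxy}-8-methoxy-3-methylisoquinoline-7-carbaldehyde | COCOc1cc(CC(C)=O)c(COc2cc3cc(C)ncc3c(OC)c2C=O)c(OC)c1C1OCCO1 | intermediate
14 | eight-membered β-hydroxy ketone, C7–CH(OH)–CH(COCH3)–ring A, racemic mixture of diastereomers | COc1c(C3OCCO3)c(OCOC)cc2c1COc1cc3cc(C)ncc3c(OC)c1C(O)C2C(C)=O | intermediate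
15 | eight-membered 1,3-diketone, C7–C(=O)–CH(COCH3)–ring A | COc1c(C3OCCO3)c(OCOC)cc2c1COc1cc3cc(C)ncc3c(OC)c1C(=O)C2C(C)=O | intermediate
16 | eight-membered hydroxy ketone, Cα (R), (S)-1-hydroxyethyl group | COc1c(C3OCCO3)c(OCOC)cc2c1COc1cc3cc(C)ncc3c(OC)c1C(=O)[C@H]2[C@H](C)O | intermediate
17 | eight-membered anti-diol, carbinol carbon (R), Cα (R), (S)-1-hydroxyethyl group | COc1c(C3OCCO3)c(OCOC)cc2c1COc1cc3cc(C)ncc3c(OC)c1[C@H](O)[C@H]2[C@H](C)O | intermediate
18 | key-step precursor, side-chain acetate of 17: carbinol carbon (R), Cα (S), (S)-1-acetoxyethyl group | COc1c(C3OCCO3)c(OCOC)cc2c1COc1cc3cc(C)ncc3c(OC)c1[C@H](O)[C@H]2[C@H](C)OC(C)=O | intermediate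
19 | oxocarbenium ion formed from 18 at the ring-A benzylic carbon | COc1c(C3OCCO3)c(OCOC)cc2c1C=[O+]c1cc3cc(C)ncc3c(OC)c1[C@H](O)[C@H]2[C@H](C)OC(C)=O | intermediate (not isolated)
20 | bridged acetal with (S)-1-acetoxyethyl side chain: acetal carbon (R), O–CH carbon (R), Cα (R) | COc1c(C3OCCO3)c(OCOC)cc2c1[C@H]1Oc3cc4cc(C)ncc4c(OC)c3[C@H](O1)[C@H]2[C@H](C)OC(C)=O | intermediate
21 | bridged acetal with free (S)-1-hydroxyethyl side chain: acetal carbon (R), O–CH carbon (R), Cα (R) | COc1c(C3OCCO3)c(OCOC)cc2c1[C@H]1Oc3cc4cc(C)ncc4c(OC)c3[C@H](O1)[C@H]2[C@H](C)O | intermediate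
22 | bridged acetal methyl ketone: acetal carbon (R), O–CH carbon (R), acetyl-bearing carbon (S), dioxolane and MOM ether on ring A | COc1c(C3OCCO3)c(OCOC)cc2c1[C@H]1Oc3cc4cc(C)ncc4c(OC)c3[C@H](O1)[C@H]2C(C)=O | intermediate
23 | CNP0584953.1: acetal carbon (R), O–CH carbon (R), acetyl-bearing carbon (S) | COc1c(C=O)c(O)cc2c1[C@H]1Oc3cc4cc(C)ncc4c(OC)c3[C@H](O1)[C@H]2C(C)=O | target

Total step count: 18.
Longest linear sequence: 18 steps (steps 1–6, then 7–8 to the isoquinoline partner, then 9–18; both coupling partners descend from 9).

Steps most likely to fail

1. Step 15. What may go wrong: capture of the cation by traces of water or by the hydroquinone may outrun the transannular closure, so that the benzyl aryl ether is cleaved instead of cyclised. Fallback, from 18 back to 20: the cleavage is accepted and the acetal is made by condensation. DDQ in CH2Cl2/pH 7 buffer cleaves 18 oxidatively to the seco hydroxy aldehyde F1, which has the aldehyde on ring A and the free isoquinolin-6-ol next to the carbinol. Camphorsulfonic acid (catalytic) with 4 Å molecular sieves in CH2Cl2 should then condense the aldehyde with this o-hydroxybenzylic alcohol unit to the 4H-1,3-benzodioxine under thermodynamic control, which is 20.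

2. Step 10. What may go wrong: reversal of the aldol addition (retro-aldol cleavage of the lithium aldolate of a stabilised benzylic enolate in a medium ring) or bimolecular condensation. Fallback, from 13 back to 14: the enolate is generated reductively and held as a samarium chelate. Phenyltrimethylammonium tribromide in THF at 0 °C should brominate the benzylic ketone α-carbon of 13 to the bromo ketone F2. Slow addition of F2 to SmI2 in THF at −78 °C (intramolecular samarium Reformatsky reaction) should give an aldolate that does not revert at this temperature, and after a cold quench 14.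

3. Step 12. What may go wrong: poor facial selectivity of hydride transfer, or racemisation of Cα that is too slow in the medium ring, so that stereoisomers accumulate. Fallback, from 15 back to 17: catalyst control is replaced by an enzymatic resolution. Transfer hydrogenation with the achiral complex RuCl(p-cymene)(TsNCH2CH2NH2) and HCO2H/Et3N should give the racemic syn hydroxy ketone, that is 16 together with its mirror image ent-16 F3. The directed reduction of step 13 then gives the racemic diol, 17 together with ent-17 F4. Burkholderia cepacia lipase with vinyl acetate in t-BuOMe should acetylate only the (R)-configured methyl carbinol, that of ent-17, to ent-18 F5; the untouched 17 is separated and carried into step 14.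

Further compounds
F1 | step 15 | seco hydroxy aldehyde: ring-A aldehyde, free isoquinolin-6-ol, carbinol carbon (R), Cα (S), (S)-1-acetoxyethyl group | COc1c(C3OCCO3)c(OCOC)cc(c1C=O)[C@H]([C@H](C)OC(C)=O)[C@@H](O)c1c(O)cc2cc(C)ncc2c1OC
F2 | step 10 | bromo ketone: 13 brominated at the benzylic ketone α-carbon, racemic | COCOc1cc(C(Br)C(C)=O)c(COc2cc3cc(C)ncc3c(OC)c2C=O)c(OC)c1C1OCCO1
F3 | step 12 | ent-16, mirror image of 16, formed with 16 as the racemate | COc1c(C3OCCO3)c(OCOC)cc2c1COc1cc3cc(C)ncc3c(OC)c1C(=O)[C@@H]2[C@@H](C)O
F4 | step 12 | ent-17, mirror image of 17, formed with 17 as the racemate | COc1c(C3OCCO3)c(OCOC)cc2c1COc1cc3cc(C)ncc3c(OC)c1[C@@H](O)[C@@H]2[C@@H](C)O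
F5 | step 12 | ent-18, mirror image of 18 | COc1c(C3OCCO3)c(OCOC)cc2c1COc1cc3cc(C)ncc3c(OC)c1[C@@H](O)[C@@H]2[C@@H](C)OC(C)=O
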